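A small charge does the work here: 8.8 µM of second catalyst against 0.0010 M of substrate.

all flasks: free catalyst 0.20 mM
- elm: substrate 0.0010 M; reagent 0.95 mM; second catalyst 8.8 µM; temperature −10 °C; run made earlier
- maple: substrate 6.7 × 10⁻⁴ M; reagent 0.95 mM; second catalyst 8.8 µM; temperature 5 °C; run made earlier
- larch: substrate 0.0015 M; reagent 0.95 mM; second catalyst 8.8 µM; temperature −10 °C; run made earlier
- cedar: substrate 0.0010 M; reagent 0.95 mM; second catalyst 4.4 µM; temperature 5 °C; run made earlier
- beta: substrate 0.0010 M (in portions, 4, over 12 min); reagent 0.950 mM; second catalyst 8.8 µM; temperature 5 °C; first portion at the start, last at 12 min; time 15 min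
- theta: substrate 0.0010 M; reagent 0.950 mM (fed, over 12 min); second catalyst 8.8 µM; the addition at −15 °C, then warmed to 5 °C; the feed brings no volume worth counting; time 15 min
- delta: substrate 0.0010 M; reagent 0.950 mM; second catalyst 8.8 µM; temperature 5 °C; everything together at the start; time 15 min
- epsilon: substrate 0.0010 M; reagent 0.950 mM (fed, over 12 min); second catalyst 8.8 µM; temperature 5 °C; all else is in the flask from the start; the feed brings no volume worth counting; time 15 min

| run | time / min | side product / % | target / % |
|---|---|---|---|
| elm | 3.00 | 1.9 | 1.6 |
| elm | 4.00 | 2.2 | 2.0 |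
| elm | 6.00 | 1.6 | 3.0 |
| elm | 8.00 | 3.5 | 4.8 |
| elm | 12.0 | 5.7 | 5.8 |
| elm | 20.0 | 10.0 | 8.0 |
| elm | 30.0 | 17.8 | 10.7 |
| maple | 1.00 | 1.1 | 1.9 |
| maple | 1.33 | 1.1 | 3.2 |
| maple | 2.00 | 2.8 | 4.5 |
| maple | 3.00 | 5.9 | 5.6 |
| maple | 5.00 | 11.9 | 8.3 |
| maple | 8.00 | 23.0 | 10.3 |
| maple | 12.0 | 37.8 | 12.9 |
| larch | 1.33 | 0.4 | 0.6 |
| larch | 4.00 | 1.4 | 0.9 |
| larch | 6.00 | 2.4 | 2.3 |
| larch | 10.0 | 3.9 | 2.5 |
| larch | 15.0 | 6.2 | 3.3 |
| larch | 20.0 | 9.4 | 4.6 |
| larch | 25.0 | 11.7 | 4.3 |
| cedar | 2.50 | 2.7 | 2.0 |
| cedar | 5.00 | 5.2 | 2.0 |
| cedar | 8.00 | 10.8 | 1.2 |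
| cedar | 10.0 | 13.9 | 2.6 |
| cedar | 12.0 | 17.5 | 2.5 |

(each reading ± 0.5 percentage points)

- percent here means substrate units held: one side product counts as two

1. the flask that comes out highest in amount of side product, in percent of the substrate charged; "all alike" if 1.5 percentage points covers them all (beta / theta / delta / epsilon / all alike)
2. amount of side product at the end, in percent of the substrate charged, beta
3. amount of side product at the end, in percent of the substrate charged, theta
4. amount of side product at the end, in percent of the substrate charged, delta
5. amount of side product at the end, in percent of the substrate charged, epsilon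

Which numbers must we know well? Take target held plus half the side product, which counts all target made if one side product holds one target, and reckon it per minute in mM. Substrate can be far off: larch, with 1.50 times elm's substrate, streams 0.00609 mM/min up to its last reading against 0.00653 mM/min in elm, so larch is no faster. So beta's portions should leave this stream alone. Second catalyst looks to count one for one: cedar, with half maple's and more substrate, streams 0.00938 mM/min, about half of maple's. But beta, theta, delta and epsilon share that charge, and share their free catalyst. We take the rate-limiting step to be first order in reagent, an assumption, since no run varied reagent. Then epsilon's feed offers on average 0.600 of the full reagent. Temperature counts for theta's cold stage.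

The number to hold is then maple's turnover stream, all target made per minute at 5 °C: 0.0178 mM/min, or 26.6% of the charge by 15 min. Standing target comes off this, and the rest counts twice as side product. Cedar's last reading held 2.5% of target at half the stream, so we reckon 5.00% of target in delta and 43.3% side product. Epsilon streams 16.0%, giving 22.0%. We liken beta's thin substrate to maple, whose last target reading equals 8.64% of our charge, giving 36.0%. From elm to maple the stream rises 2.73 times, so at −15 °C we expect it 3.79 times slower; theta then streams 8.14%, giving 6.27%. We call delta highest.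

The forecast names epsilon, with 27% for beta, 10% for theta, 43% for delta and 46% for epsilon, and says of epsilon: “no run varied reagent, so this is a real guess”.

The flasks give 35.9% for beta, 8.60% for theta, 40.4% for delta and 23.4% for epsilon, so delta stands highest.

    substrate + free catalyst ⇌ free catalyst + open intermediate (K = 1.00, k = 590 /M/s, Ea = 42.0 kJ/mol, ΔH = −62.0 kJ/mol)
    second catalyst + open intermediate ⇌ catalyst intermediate (K = 52000 /M, k = 1.30 × 10⁵ /M/s, Ea = 30.0 kJ/mol, ΔH = −4.00 kJ/mol)
    reagent + catalyst intermediate → second catalyst + target (k = 43.0 /M/s, Ea = 44.0 kJ/mol)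
    2 free catalyst ⇌ resting dimer, settled at all times (K = 1.20 × 10⁵ /M, ΔH = −13.0 kJ/mol)
    substrate + target → side product (k = 14.0 /M/s, Ea = 41.0 kJ/mol)
    (constants at 5 °C)

In delta, half the turnover of the substrate step is done by 0.395 min, but half that of the reagent step takes until 6.88 min, much later. At 15.0 min catalyst intermediate holds 93.1% of the second catalyst in delta. The turnover stream adds up to 26.1% in delta against our 26.6%, and to 16.6% in epsilon against our 16.0%.

The numbers in the tables are calculated for an exercise; scatter was added.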